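**Strategy.** Each outer ring is a 2‑butanoylfilicinic acid: a cyclohexadienone whose C‑1 (C=O), C‑3 and C‑5 (C–OH) carry oxygen and whose C‑6 is quaternary (CMe2). The ring is cut into a malonyl unit (C‑1, C‑2, C‑3) and an isopropyl methyl ketone unit (C‑4, C‑5, C‑6). One operation, an Effenberger‑type α,α′‑annulation of the tetrasubstituted silyl enol ether of 3‑methylbutan‑2‑one with malonyl dichloride, forms C‑1–C‑6 and C‑3–C‑4; the quaternary C‑6, made first, rules out the usual 2‑pyranone. Butanoylation at C‑2 and a two‑fold Mannich‑base (o‑quinone methide) coupling through C‑4 with bis(aminomethyl)butanoylphloroglucinol then complete the trimer.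

Key step: step 2

Remark: the target and its precursors are mixtures of enol tautomers; each is written in one tautomer and tautomers are treated as one compound. The target has no stereocentre, so no step needs stereocontrol. Compound 7 enters step 6 twice.

**Step 1**
Reactants: 1 3‑bromo‑3‑methylbutan‑2‑one
Product: 2 2‑methyl‑3‑(trimethylsilyloxy)but‑2‑ene
Conditions: Zn dust, Me3SiCl, TMEDA, Et2O, 0 °C to rt; distillation
Reagents that add atoms: chlorotrimethylsilane, C[Si](C)(C)Cl
Why: Zinc inserts into the tertiary C–Br bond (Reformatsky‑type zinc enolate) and chlorotrimethylsilane traps the enolate on oxygen, so the enol double bond should lie only on the isopropyl side (reductive silylation of an α‑bromo ketone); no stereocentre is formed.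

**Step 2**
Reactants: 2 2‑methyl‑3‑(trimethylsilyloxy)but‑2‑ene; 3 malonyl dichloride
Product: 5 filicinic acid (3,5‑dihydroxy‑4,4‑dimethylcyclohexa‑2,5‑dien‑1‑one), via 4,4‑dimethyl‑3,5‑dioxohexanoyl chloride 4 (not isolated)
Conditions: 3 (1.1 equiv), Et2O, −20 °C to rt; then KOH, BnEt3NCl, H2O, rt; then aq HCl
Reagents that add atoms: none
Why: Proposed new method: the nucleophilic CMe2 carbon of 2 should attack malonyl dichloride (or the chlorocarbonylketene formed from it) and lose chlorotrimethylsilane to give keto acid chloride 4 with the quaternary carbon in place, after which the methyl ketone of 4 enolises toward CH3 and that carbon is acylated by the remaining acid chloride, so that the C(=O)–CMe2 bond and the C(=O)–CH2 bond of the ring both form in one flask. The closest known reaction type is the Effenberger cyclization, the α,α′‑annulation of cyclic ketone enol ethers with malonyl dichloride to bicyclo[3.3.1]nonane‑2,4,9‑triones finished by the same KOH/BnEt3NCl treatment; its transfer to an acyclic enol ether to give a monocyclic trione is the new element. The six‑membered ring closes by a 6‑(enolendo)‑exo‑trig C‑acylation. No stereocentre is formed, since the new quaternary carbon carries two methyl groups. The step needs C‑ over O‑acylation in the closure and must avoid the 4‑hydroxy‑2‑pyranone that acyclic enol ethers normally give with this reagent. The quaternary carbon made in the first acylation cannot become part of an aromatic pyranone, and the aqueous hydroxide stage under phase transfer is expected to return any O‑acylated enol‑ester isomer by acyl transfer to the delocalised, strongly acidic trione anion.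

**Step 3**
Reactants: 5 filicinic acid; 6 butanoyl chloride
Product: 7 butyrylfilicinic acid (2‑butanoyl‑3,5‑dihydroxy‑6,6‑dimethylcyclohexa‑2,4‑dien‑1‑one)
Conditions: 6 (1.1 equiv), AlCl3, PhNO2, rt to 50 °C; then ice, aq HCl
Reagents that add atoms: none
Why: Friedel–Crafts C‑acylation of the enolised trione (a vinylogous acid), a well‑established route to acylfilicinic acids; the two free ring CH positions of 5 are related by symmetry, so only one mono‑acyl product can form, and the first acyl group deactivates the ring toward a second.

**Step 4**
Reactants: 8 phloroglucinol; 6 butanoyl chloride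
Product: 9 1‑(2,4,6‑trihydroxyphenyl)butan‑1‑one (butyrylphloroglucinol)
Conditions: 6 (1.0 equiv), AlCl3, PhNO2/CH2Cl2, 0 °C to 40 °C; then ice, aq HCl
Reagents that add atoms: none
Why: Friedel–Crafts acylation of the very electron‑rich arene; the first acyl group, chelated to aluminium through the ortho hydroxyls, deactivates the ring, so mono‑acylation should prevail.

**Step 5**
Reactants: 9 1‑(2,4,6‑trihydroxyphenyl)butan‑1‑one; 10 N,N,N′,N′‑tetramethylmethanediamine
Product: 11 1‑{3,5‑bis[(dimethylamino)methyl]‑2,4,6‑trihydroxyphenyl}butan‑1‑one
Conditions: 10 (2.5 equiv), 1,4‑dioxane, 0 °C to rt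
Reagents that add atoms: none
Why: Phenolic Mannich reaction: the acidic acylphloroglucinol protonates the aminal to the N,N‑dimethylmethyleneiminium ion, which substitutes the only two free ring positions (C‑3 and C‑5); excess aminal should keep the first Mannich base from alkylating unreacted 9.

**Step 6**
Reactants: 11 1‑{3,5‑bis[(dimethylamino)methyl]‑2,4,6‑trihydroxyphenyl}butan‑1‑one; 7 butyrylfilicinic acid (two molecules)
Product: 12 the target, filixic acid BBB (1‑{3,5‑bis[(5‑butanoyl‑2,6‑dihydroxy‑3,3‑dimethyl‑4‑oxocyclohexa‑1,5‑dien‑1‑yl)methyl]‑2,4,6‑trihydroxyphenyl}butan‑1‑one)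
Conditions: 7 (2.2 equiv), 1,4‑dioxane, 90 °C, N2 stream; then dilute aq HCl wash, crystallisation
Reagents that add atoms: none
Why: Each o‑hydroxybenzylamine should lose dimethylamine on heating to give an o‑quinone methide, which is captured at its exocyclic carbon by the only free ring carbon (C‑4) of the vinylogous acid 7 (Mannich‑base alkylation, a conjugate addition); 11 has no free ring carbon and cannot self‑condense, and no stereocentre is formed.

**Compound list**
1 | 3‑bromo‑3‑methylbutan‑2‑one | CC(=O)C(C)(C)Br | starting material
2 | 2‑methyl‑3‑(trimethylsilyloxy)but‑2‑ene | CC(C)=C(C)O[Si](C)(C)C | intermediate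
3 | malonyl dichloride (propanedioyl dichloride) | O=C(Cl)CC(=O)Cl | starting material
4 | 4,4‑dimethyl‑3,5‑dioxohexanoyl chloride | CC(=O)C(C)(C)C(=O)CC(=O)Cl | intermediate (not isolated)
5 | filicinic acid (3,5‑dihydroxy‑4,4‑dimethylcyclohexa‑2,5‑dien‑1‑one) | CC1(C)C(O)=CC(=O)C=C1O | intermediate
6 | butanoyl chloride | CCCC(=O)Cl | starting material
7 | butyrylfilicinic acid (2‑butanoyl‑3,5‑dihydroxy‑6,6‑dimethylcyclohexa‑2,4‑dien‑1‑one) | CCCC(=O)C1=C(O)C=C(O)C(C)(C)C1=O | intermediate
8 | phloroglucinol (benzene‑1,3,5‑triol) | Oc1cc(O)cc(O)c1 | starting material
9 | 1‑(2,4,6‑trihydroxyphenyl)butan‑1‑one | CCCC(=O)c1c(O)cc(O)cc1O | intermediate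
10 | N,N,N′,N′‑tetramethylmethanediamine | CN(C)CN(C)C | starting material
11 | 1‑{3,5‑bis[(dimethylamino)methyl]‑2,4,6‑trihydroxyphenyl}butan‑1‑one | CCCC(=O)c1c(O)c(CN(C)C)c(O)c(CN(C)C)c1O | intermediate
12 | filixic acid BBB (CNP0086314.0) | CCCC(=O)C1=C(O)C(Cc2c(O)c(CC3=C(O)C(C)(C)C(=O)C(C(=O)CCC)=C3O)c(O)c(C(=O)CCC)c2O)=C(O)C(C)(C)C1=O | target

**Count.** Total steps: 6. Longest linear sequence: 4 steps (steps 1, 2, 3, 6); the second branch (steps 4, 5) joins at step 6.

**Steps most likely to fail**

1. Step 2 (Proposed new method). The second acylation may close through the enol oxygen instead of carbon. Malonyl dichloride may also self‑condense by way of chlorocarbonylketene, and hydroxide may cleave the non‑enolisable 1,3‑diketone around the quaternary carbon (retro‑Claisen) before the ring has closed. Fallback with known chemistry: the outer ring is made by dearomatising geminal C‑methylation instead of ring construction. The fallback sets out from 1‑(2,4,6‑trihydroxyphenyl)butan‑1‑one 9, which is treated with iodomethane (about 2 equiv) and NaOMe in MeOH at 0 °C to rt; double C‑alkylation at one free ring carbon should give butyrylfilicinic acid 7, where the fallback comes back to the route. Steps 1 to 3 are then not needed and no new compound is made (F0).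

2. Step 6. At 90 °C in the presence of the liberated amine the methylene bridges may scramble by retro‑Michael cleavage and recombination, and the second alkylation may stay incomplete. Fallback: the roles of the partners are reversed so that the electrophile forms under milder conditions. The fallback sets out from butyrylfilicinic acid 7, which is aminomethylated with N,N,N′,N′‑tetramethylmethanediamine 10 in 1,4‑dioxane at 0 °C to rt to give 2‑butanoyl‑4‑[(dimethylamino)methyl]‑3,5‑dihydroxy‑6,6‑dimethylcyclohexa‑2,4‑dien‑1‑one F1. Two equivalents of this Mannich base are then warmed (rt to 40 °C) with 1‑(2,4,6‑trihydroxyphenyl)butan‑1‑one 9. Loss of dimethylamine from a 1,3‑dione Mannich base is much easier than from a phenolic one, and the resulting 2‑methylene trione should be captured by the two free arene carbons of 9, which leads back to the route at the target 12.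

3. Step 5. The first‑formed Mannich base may lose amine and alkylate unreacted 9, giving diarylmethane oligomers, or the second aminomethylation may stall. Fallback: the bridges are made by formaldehyde condensation without any aminomethyl intermediate. The fallback sets out from 1‑(2,4,6‑trihydroxyphenyl)butan‑1‑one 9, which is condensed with butyrylfilicinic acid 7 (at least 2 equiv) and aqueous formaldehyde in dilute aqueous KOH at 0 °C to rt. Statistical homo‑coupling is accepted and the trimer is separated by chromatography, which leads back to the route at the target 12; no new compound is made (F0).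

**Further compounds**
F0 | step 2 | none | none
F1 | step 6 | 2‑butanoyl‑4‑[(dimethylamino)methyl]‑3,5‑dihydroxy‑6,6‑dimethylcyclohexa‑2,4‑dien‑1‑one | CCCC(=O)C1=C(O)C(CN(C)C)=C(O)C(C)(C)C1=O
F0 | step 5 | none | none
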